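The smallest charge of solid reagent among the flasks asked about, 1.20 equiv in summer, is the one to balance first.

the same everywhere: starting material 0.43 M (fed, over 20 min)
- south-east: solid reagent 0.97 equiv; run made earlier
- west: solid reagent 4 equiv; run made earlier
- summer: solid reagent 1.20 equiv; time 2.0 h
- autumn: solid reagent 2.50 equiv; time 2.0 h
- spring: solid reagent 5.00 equiv; time 2.0 h

| run | time / min | single product / % | double product / % |
|---|---|---|---|
| south-east | 8.00 | 0 | 0 |
| south-east | 20.0 | 1.0 | 0 |
| south-east | 40.0 | 4.4 | 0 |
| south-east | 60.0 | 7.6 | 0.3 |
| west | 8.00 | 0.4 | 0 |
| west | 20.0 | 0.9 | 0 |
| west | 40.0 | 3.9 | 0.2 |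
| west | 60.0 | 6.9 | 0.3 |

(each reading ± 0.3 percentage points)

- solid, in amounts per volume of the solution: solid reagent
- at the start none of the solid reagent is in solution
- "hardly changes" means that all values lie within two and a half points (for a concentration: within two and a half percent of the largest)
- percentages count the whole charge, also what has not yet gone in

1. share of single product in all that became single product or double product for summer, autumn, spring, in this order
2. how that number moves from the first to the last of them (rises all the way / falls, then rises / rises, then falls / hardly changes / falls all the way)

Does the amount of solid show in the rate at all? At 60.0 min the south-east run, with 0.97 equiv, holds 7.6 % single product and the west run, with 4 equiv, holds 6.9 %. That gap of 0.7 percentage points stands against a scatter of 0.3 points per reading, and the run with less solid is the one ahead, so you read no gain from more solid.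

How much, then, does a flask draw by 2.0 h? After the feed, single product in the south-east run climbs by 0.0990 h⁻¹ of the charge, and a straight line carries it to 17.5 %. You take double product to grow out of single product and let it rise with the square of the time since mid-feed, from 0.3 % to 1.45 %. Counting one reagent for single product and two for double product, you reckon the demand at 0.0877 M.

The solid charged per volume in summer, divided by that demand, gives 5.88. This ratio is the reserve, and above one the solid outlasts the reckoned demand. Summer clears that mark, and autumn and spring hold more solid, so your reckoning gives one share for all of them, 92.3 %.

The forecast gives 92 %, 92 % and 92 %, hardly changes: “Reagent use is only about 0.2 equiv, so solid remains even at 1.20 equiv.”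

The flasks give 87.1 %, 87.1 % and 87.1 %, hardly changes.

    partner + other mono adduct → double product + by-product (k = 5.34 × 10⁻⁴ M⁻¹ s⁻¹)
    starting material + partner → single product + by-product (k = 9.12 × 10⁻⁴ M⁻¹ s⁻¹)
    starting material + partner → other mono adduct + by-product (k = 8.27 × 10⁻⁴ M⁻¹ s⁻¹)
    partner + single product → double product + by-product (k = 6.51 × 10⁻⁴ M⁻¹ s⁻¹)
    solid reagent ⇌ partner, rate k5*(cs5 - [partner]) while solid is left; crystals form when [partner] > cs5 (solubility = 0.370 M, k = 8.24 × 10⁻⁵ s⁻¹)

At 0.980 h in summer, starting material has a half-life of 5.7 h towards single product and 6.3 h towards other mono adduct; at 2.0 h, 15.0 % other mono adduct stands beside 16.3 % single product, and by-product plus partner come to 0.199 M, more than the demand of 0.0877 M, which moves the reserve from 5.88 to 2.59, with 61.4 % of the solid left. Summer at 20.0 h has its reserve at 1.00: the solid, now the limiting reagent, stands at 0 %, c(partner) at 2.78 × 10⁻⁷ M, and the share at 46.4 %, against 0.0996 % in autumn at 20.0 h, where c(partner) is 0.217 M.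

(The earlier runs and the new flask are calculated on assumed constants; scatter was added.)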